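## Retrosynthetic overview

1. The last operation is hydrogenolysis of five benzyl ethers.
2. C4–C8' bond: 8-metallated tri-O-benzyl-epiafzelechin adds to the C4 carbonyl of an (S)-flavanone; hydride reduction of the C4 cation trans to the C2 aryl group gives the 2,4-cis (4S) flavan.
3. Upper pyran ring C: the O1–C2 bond is closed by a catalytic enantioselective oxa-Michael cyclisation of a 2'-hydroxychalcone (sets 2S; new catalysis).
4. Lower pyran ring F: the O1'–C2' bond is closed by an organocatalytic oxa-Michael/aldol annulation of a salicylaldehyde with an enal (sets 2'R); Baeyer–Villiger oxygenation at C3' and hydride reduction then give the 2',3'-cis alcohol.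
5. Ring order: ring F, then ring C, then union and deprotection, all from 2,4,6-trihydroxybenzaldehyde, 4-(benzyloxy)benzaldehyde and 4'-benzyloxy-2'-hydroxyacetophenone.

Assumption: the SMILES is read as upper unit 2S,4S (C2 and C4 aryl groups cis) and lower unit 2R,3R (2,3-cis); upper rings are A (benzo), C (pyran), B (aryl), lower rings are D, F, E, and primed locants belong to the lower unit.

## Route

Step 1
Reactants: 1 2,4,6-trihydroxybenzaldehyde
Product: 2 4,6-bis(benzyloxy)-2-hydroxybenzaldehyde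
Conditions: BnBr (2.05 equiv), K2CO3 (2.1 equiv), DMF, 0 °C → rt
Reagents that add atoms: benzyl bromide, BrCc1ccccc1
Why: Williamson etherification; the para OH and one ortho OH react, while the remaining ortho OH stays hydrogen-bonded to the formyl group and is left free.

Step 2
Reactants: 3 4-(benzyloxy)benzaldehyde; 4 (triphenylphosphoranylidene)acetaldehyde
Product: 5 (E)-3-[4-(benzyloxy)phenyl]prop-2-enal
Conditions: toluene, 80 °C
Reagents that add atoms: none
Why: Wittig olefination with a stabilised ylide gives the E-enal.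

Step 3
Reactants: 2 4,6-bis(benzyloxy)-2-hydroxybenzaldehyde; 5 (E)-3-[4-(benzyloxy)phenyl]prop-2-enal
Product: 6 (R)-5,7-bis(benzyloxy)-2-[4-(benzyloxy)phenyl]-2H-chromene-3-carbaldehyde
Conditions: (S)-2-[diphenyl(trimethylsilyloxy)methyl]pyrrolidine (20 mol%), 2-nitrobenzoic acid (20 mol%), 4 Å molecular sieves, toluene, rt → 40 °C
Reagents that add atoms: none
Why: Iminium/enamine-catalysed domino oxa-Michael/aldol condensation; the phenol oxygen adds to the β-carbon of the E-iminium ion on the face not shielded by the CPh2(OSiMe3) group, which sets C2 as R, and the enamine then closes onto the formyl group and dehydrates.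

Step 4
Reactants: 6 (R)-5,7-bis(benzyloxy)-2-[4-(benzyloxy)phenyl]-2H-chromene-3-carbaldehyde
Product: 8 (R)-5,7-bis(benzyloxy)-2-[4-(benzyloxy)phenyl]chroman-3-one, via enol formate 7 (not isolated)
Conditions: mCPBA (1.05 equiv), CH2Cl2, 0 °C; then MeOH, NaHCO3 (cat.), 0 °C
Reagents that add atoms: 3-chloroperoxybenzoic acid (mCPBA), O=C(OO)c1cccc(Cl)c1
Why: Baeyer–Villiger oxidation of the α-substituted enal with migration of the electron-rich alkenyl group gives the enol formate, and its methanolysis releases the ketone by protonation at C4, so C2 is not touched.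

Step 5
Reactants: 8 (R)-5,7-bis(benzyloxy)-2-[4-(benzyloxy)phenyl]chroman-3-one
Product: 9 (2R,3R)-5,7-bis(benzyloxy)-2-[4-(benzyloxy)phenyl]chroman-3-ol
Conditions: LiBH(s-Bu)3, THF, −78 °C; then H2O
Reagents that add atoms: none
Why: Diastereoselective ketone reduction; the bulky hydride approaches C3 from the face remote from the C2 aryl group and gives the axial, 2,3-cis alcohol (3R).

Step 6
Reactants: 9 (2R,3R)-5,7-bis(benzyloxy)-2-[4-(benzyloxy)phenyl]chroman-3-ol
Product: 10 (2R,3R)-5,7-bis(benzyloxy)-2-[4-(benzyloxy)phenyl]-8-bromochroman-3-ol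
Conditions: NBS (1.0 equiv), CH2Cl2, −40 °C → rt, dark
Reagents that add atoms: N-bromosuccinimide, O=C1CCC(=O)N1Br
Why: Electrophilic aromatic bromination, which on O-benzylated flavan-3-ols takes place selectively at C8 of ring D.

Step 7
Reactants: 11 1-[4-(benzyloxy)-2-hydroxyphenyl]ethan-1-one; 3 4-(benzyloxy)benzaldehyde
Product: 12 (E)-1-[4-(benzyloxy)-2-hydroxyphenyl]-3-[4-(benzyloxy)phenyl]prop-2-en-1-one
Conditions: KOH (aq.), EtOH, rt
Reagents that add atoms: none
Why: Claisen–Schmidt aldol condensation gives the E-chalcone.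

Step 8
Reactants: 12 (E)-1-[4-(benzyloxy)-2-hydroxyphenyl]-3-[4-(benzyloxy)phenyl]prop-2-en-1-one
Product: 13 (S)-7-(benzyloxy)-2-[4-(benzyloxy)phenyl]chroman-4-one
Conditions: 1-[3,5-bis(trifluoromethyl)phenyl]-3-[3,3-dimethyl-1-{[tris(4-methoxyphenyl)-λ5-phosphanylidene]amino}butan-2-yl]thiourea (10 mol%; antipode chosen to give (S)-13), 4 Å molecular sieves, toluene, −20 → 0 °C, stopped at ca. 90% conversion, filtered cold through acid-washed silica; recovered 12 recycled
Reagents that add atoms: none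
Why: Proposed new method: the iminophosphorane (a superbase) fully deprotonates the carbonyl-chelated 2'-OH and holds the phenoxide as a chiral ion pair while the thiourea binds the enone carbonyl, so the 6-endo-trig C–O closure takes place on one enone face and the enolate is C-protonated by the iminophosphoranium N–H before retro-addition can erode the ee, which sets C2 as S (aryl on the α face); the closest known reactions are iminophosphorane–thiourea-catalysed oxa-Michael additions of alcohols to unsaturated esters and the cinchona-thiourea cyclisation of ester-activated 2'-hydroxychalcones, whereas unactivated 2'-hydroxychalcones have so far given only modest ee.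

Step 9
Reactants: 10 (2R,3R)-5,7-bis(benzyloxy)-2-[4-(benzyloxy)phenyl]-8-bromochroman-3-ol; 13 (S)-7-(benzyloxy)-2-[4-(benzyloxy)phenyl]chroman-4-one
Product: 17 (2R,3R)-5,7-bis(benzyloxy)-8-[(2S,4S)-7-(benzyloxy)-2-[4-(benzyloxy)phenyl]chroman-4-yl]-2-[4-(benzyloxy)phenyl]chroman-3-ol, via aryllithium 14 (not isolated), via organocerium 15 (not isolated), via carbinol 16 (not isolated)
Conditions: 10 (1.3 equiv), n-BuLi (2.1 equiv per 10), THF, −78 °C; CeCl3 (anhydrous), −78 °C; 13, −78 → −40 °C; then CH2Cl2, Bu3SnH (3 equiv), TFA (excess), −78 → 0 °C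
Reagents that add atoms: none
Why: Bromine–lithium exchange, organocerium 1,2-addition to the enolisable ketone and ionic hydrogenation of the doubly benzylic carbinol; the hydride adds pseudo-axially to the planar C4 cation, trans to the equatorial C2 aryl group, so ring D ends up cis to ring B (4S).

Step 10
Reactants: 17 (2R,3R)-5,7-bis(benzyloxy)-8-[(2S,4S)-7-(benzyloxy)-2-[4-(benzyloxy)phenyl]chroman-4-yl]-2-[4-(benzyloxy)phenyl]chroman-3-ol
Product: 18 (2R,3R)-8-[(2S,4S)-7-hydroxy-2-(4-hydroxyphenyl)chroman-4-yl]-2-(4-hydroxyphenyl)chroman-3,5,7-triol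
Conditions: H2 (1 atm), Pd(OH)2/C, THF/MeOH (1:1), rt
Reagents that add atoms: none
Why: Catalytic hydrogenolysis removes the five benzyl ethers without touching any stereocentre, since the cyclic benzylic C2–O bonds of flavans survive these conditions.

## Compound list

1 | 2,4,6-trihydroxybenzaldehyde | O=Cc1c(O)cc(O)cc1O | starting material
2 | 4,6-bis(benzyloxy)-2-hydroxybenzaldehyde | O=Cc1c(O)cc(OCc2ccccc2)cc1OCc1ccccc1 | intermediate
3 | 4-(benzyloxy)benzaldehyde | O=Cc1ccc(OCc2ccccc2)cc1 | starting material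
4 | (triphenylphosphoranylidene)acetaldehyde | O=CC=P(c1ccccc1)(c1ccccc1)c1ccccc1 | starting material
5 | (E)-3-[4-(benzyloxy)phenyl]prop-2-enal | O=C/C=C/c1ccc(OCc2ccccc2)cc1 | intermediate
6 | (R)-5,7-bis(benzyloxy)-2-[4-(benzyloxy)phenyl]-2H-chromene-3-carbaldehyde | c1c(OCc3ccccc3)cc(OCc3ccccc3)c2c1O[C@H](c1ccc(OCc3ccccc3)cc1)C(C=O)=C2 | intermediate
7 | (R)-5,7-bis(benzyloxy)-2-[4-(benzyloxy)phenyl]-2H-chromen-3-yl formate (enol formate) | c1c(OCc3ccccc3)cc(OCc3ccccc3)c2c1O[C@H](c1ccc(OCc3ccccc3)cc1)C(OC=O)=C2 | intermediate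
8 | (R)-5,7-bis(benzyloxy)-2-[4-(benzyloxy)phenyl]chroman-3-one | c1c(OCc3ccccc3)cc(OCc3ccccc3)c2c1O[C@H](c1ccc(OCc3ccccc3)cc1)C(=O)C2 | intermediate
9 | (2R,3R)-5,7-bis(benzyloxy)-2-[4-(benzyloxy)phenyl]chroman-3-ol (5,7,4'-tri-O-benzyl-(−)-epiafzelechin) | c1c(OCc3ccccc3)cc(OCc3ccccc3)c2c1O[C@H](c1ccc(OCc3ccccc3)cc1)[C@H](O)C2 | intermediate
10 | (2R,3R)-5,7-bis(benzyloxy)-2-[4-(benzyloxy)phenyl]-8-bromochroman-3-ol | Brc1c(OCc3ccccc3)cc(OCc3ccccc3)c2c1O[C@H](c1ccc(OCc3ccccc3)cc1)[C@H](O)C2 | intermediate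
11 | 1-[4-(benzyloxy)-2-hydroxyphenyl]ethan-1-one | CC(=O)c1ccc(OCc2ccccc2)cc1O | starting material
12 | (E)-1-[4-(benzyloxy)-2-hydroxyphenyl]-3-[4-(benzyloxy)phenyl]prop-2-en-1-one | O=C(/C=C/c1ccc(OCc2ccccc2)cc1)c1ccc(OCc2ccccc2)cc1O | intermediate
13 | (S)-7-(benzyloxy)-2-[4-(benzyloxy)phenyl]chroman-4-one | O=C1C[C@@H](c2ccc(OCc3ccccc3)cc2)Oc2cc(OCc3ccccc3)ccc12 | intermediate
14 | lithium (2R,3R)-5,7-bis(benzyloxy)-2-[4-(benzyloxy)phenyl]-8-lithiochroman-3-olate (aryllithium) | [Li]c1c(OCc3ccccc3)cc(OCc3ccccc3)c2c1O[C@H](c1ccc(OCc3ccccc3)cc1)[C@H](O[Li])C2 | intermediate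
15 | lithium (2R,3R)-5,7-bis(benzyloxy)-2-[4-(benzyloxy)phenyl]-8-(dichloroceryl)chroman-3-olate (ArCeCl2 organocerium) | Cl[Ce](Cl)c1c(OCc3ccccc3)cc(OCc3ccccc3)c2c1O[C@H](c1ccc(OCc3ccccc3)cc1)[C@H](O[Li])C2 | intermediate
16 | (2S)-7-(benzyloxy)-2-[4-(benzyloxy)phenyl]-4-[(2R,3R)-5,7-bis(benzyloxy)-2-[4-(benzyloxy)phenyl]-3-hydroxychroman-8-yl]chroman-4-ol (carbinol; C4 epimers) | OC1(c2c(OCc4ccccc4)cc(OCc4ccccc4)c3c2O[C@H](c2ccc(OCc4ccccc4)cc2)[C@H](O)C3)C[C@@H](c2ccc(OCc4ccccc4)cc2)Oc2cc(OCc4ccccc4)ccc12 | intermediate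
17 | (2R,3R)-5,7-bis(benzyloxy)-8-[(2S,4S)-7-(benzyloxy)-2-[4-(benzyloxy)phenyl]chroman-4-yl]-2-[4-(benzyloxy)phenyl]chroman-3-ol | c1ccccc1COc1ccc([C@@H]2C[C@H](c3c(OCc5ccccc5)cc(OCc5ccccc5)c4c3O[C@H](c3ccc(OCc5ccccc5)cc3)[C@H](O)C4)c3ccc(OCc5ccccc5)cc3O2)cc1 | intermediate
18 | (2R,3R)-8-[(2S,4S)-7-hydroxy-2-(4-hydroxyphenyl)chroman-4-yl]-2-(4-hydroxyphenyl)chroman-3,5,7-triol | Oc1ccc([C@@H]2C[C@H](c3c(O)cc(O)c4c3O[C@H](c3ccc(O)cc3)[C@H](O)C4)c3ccc(O)cc3O2)cc1 | target

## Step count and risk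

Total steps: 10. Longest linear sequence: 7 (steps 1, 3, 4, 5, 6, 9, 10).

Step 8 (the new ring closure) is the most uncertain step. The chelated, donor-substituted chalcone may cyclise slowly, and the ee can erode by retro-addition. The known-chemistry fallback sets out from 11 and 3 and comes back at 13; it activates the acceptor with a removable ester so that an established catalyst class suffices. C-tert-butoxycarbonylation of 11 (LiN(SiMe3)2, Boc2O, THF, −78 °C) gives tert-butyl 3-[4-(benzyloxy)-2-hydroxyphenyl]-3-oxopropanoate F1. Knoevenagel condensation of F1 with 3 (piperidine, AcOH, toluene) gives tert-butyl 2-[4-(benzyloxy)-2-hydroxybenzoyl]-3-[4-(benzyloxy)phenyl]prop-2-enoate F2. A cinchona-alkaloid-derived thiourea (10 mol%, toluene, −25 °C; the pseudo-enantiomer that gives the 2S series) closes F2 by oxa-Michael addition to tert-butyl (2S)-7-(benzyloxy)-2-[4-(benzyloxy)phenyl]-4-oxochromane-3-carboxylate F3. TsOH at 80 °C then removes the ester as isobutene and CO2 to give 13.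

Step 9 is the second risk. The 1,2-addition joins a hindered 2,6-dioxygenated aryl metal to a deactivated, enolisable ketone, and the acid stage could scramble C2 through a 2H-chromene.

Step 4 is the third risk. The peracid may over-oxidise the electron-rich enol formate or ring D, and ketone 8 can epimerise at C2 if the methanolysis is too basic. The fallback sets out from 6 and comes back at 8 and replaces the oxygen insertion by a nitrogen insertion. Pinnick oxidation (NaClO2, NaH2PO4, 2-methylbut-2-ene, t-BuOH/H2O) gives (R)-5,7-bis(benzyloxy)-2-[4-(benzyloxy)phenyl]-2H-chromene-3-carboxylic acid F4. Diphenylphosphoryl azide and Et3N (toluene, rt) give (R)-5,7-bis(benzyloxy)-2-[4-(benzyloxy)phenyl]-2H-chromene-3-carbonyl azide F5. Warming to 80 °C brings about the Curtius rearrangement to (R)-5,7-bis(benzyloxy)-2-[4-(benzyloxy)phenyl]-3-isocyanato-2H-chromene F6. Hydrolysis with 1 M HCl in THF at rt, through the enamine, gives 8.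

## Further compounds

F1 | step 8 | tert-butyl 3-[4-(benzyloxy)-2-hydroxyphenyl]-3-oxopropanoate | CC(C)(C)OC(=O)CC(=O)c1ccc(OCc2ccccc2)cc1O
F2 | step 8 | tert-butyl 2-[4-(benzyloxy)-2-hydroxybenzoyl]-3-[4-(benzyloxy)phenyl]prop-2-enoate (E/Z mixture) | CC(C)(C)OC(=O)C(=Cc1ccc(OCc2ccccc2)cc1)C(=O)c1ccc(OCc2ccccc2)cc1O
F3 | step 8 | tert-butyl (2S)-7-(benzyloxy)-2-[4-(benzyloxy)phenyl]-4-oxochromane-3-carboxylate (C3 epimers and enol) | CC(C)(C)OC(=O)C1C(=O)c2ccc(OCc3ccccc3)cc2O[C@@H]1c1ccc(OCc2ccccc2)cc1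
F4 | step 4 | (R)-5,7-bis(benzyloxy)-2-[4-(benzyloxy)phenyl]-2H-chromene-3-carboxylic acid | c1c(OCc3ccccc3)cc(OCc3ccccc3)c2c1O[C@H](c1ccc(OCc3ccccc3)cc1)C(C(=O)O)=C2
F5 | step 4 | (R)-5,7-bis(benzyloxy)-2-[4-(benzyloxy)phenyl]-2H-chromene-3-carbonyl azide | c1c(OCc3ccccc3)cc(OCc3ccccc3)c2c1O[C@H](c1ccc(OCc3ccccc3)cc1)C(C(=O)N=[N+]=[N-])=C2
F6 | step 4 | (R)-5,7-bis(benzyloxy)-2-[4-(benzyloxy)phenyl]-3-isocyanato-2H-chromene | c1c(OCc3ccccc3)cc(OCc3ccccc3)c2c1O[C@H](c1ccc(OCc3ccccc3)cc1)C(N=C=O)=C2
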